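(The earlier runs and the new flask are simulated for an exercise; scatter was added.)

In a one-step world the logarithm of the free monomer left would fall on a straight line from the first minute, but teal falls at 0.0363 h⁻¹ over its first reading and at 0.651 h⁻¹ late, much faster, so something has to build up first.

common to all: free monomer 1.9 M; impurity 9.5 mM

|  | pre-initiator | temperature | remark | time |
|---|---|---|---|---|
| red | 17 mM | 2 °C | run made earlier |  |
| teal | 26 mM | 52 °C | run made earlier |  |
| spring | 12 mM | 70 °C |  | 6.0 h |
| autumn | 12 mM | −20 °C |  | 6.0 h |
| dawn | 12 mM | 40 °C |  | 6.0 h |
| dusk | 12 mM | 10 °C |  | 6.0 h |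

| run | time / h | monomer in chains / % |
|---|---|---|
| red | 12.0 | 0 |
| red | 20.0 | 0 |
| red | 30.0 | 0 |
| red | 60.0 | 0 |
| red | 96.0 | 0.1 |
| red | 144 | 0.1 |
| teal | 2.00 | 7.0 |
| teal | 4.00 | 35.2 |
| teal | 6.00 | 69.9 |
| teal | 8.00 | 89.7 |
| teal | 10.0 | 97.2 |
| teal | 12.0 | 99.2 |

(standard deviation of a reading: 0.3 percentage points)

- the earlier runs were read with a standard deviation of 0.3 percentage points

- the flask that comes out highest in amount of monomer in chains, in percent of the free monomer charged, or "all alike" when all lie within 1.5 percentage points (spring / autumn / dawn / dusk / all alike)
- monomer in chains at the end, in percent of the free monomer charged, spring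
- monomer in chains at the end, in percent of the free monomer charged, autumn
- monomer in chains at the end, in percent of the free monomer charged, dawn
- monomer in chains at the end, in percent of the free monomer charged, dusk

The reading taken here is that the pre-initiator turns slowly, by first order, into initiator, that the impurity destroys initiator mole for mole, and that chains grow in proportion to the excess. For the new charges, minus the logarithm of one less the ratio of impurity to pre-initiator gives 1.57, and this is the impurity debt: the activation lifetimes that pass before the initiator released equals the impurity charged, which on this reading ends the induction period. Teal's middle slope of 0.383 h⁻¹, set against its late slope, gives as a reading an activation constant of 0.269 h⁻¹. Paying the debt within 6.0 h asks for 0.261 h⁻¹, so teal's constant barely clears it, and dawn, dusk and autumn, being colder than teal, are expected near zero.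

Red, still flat at 144 h, caps its constant at 0.00568 h⁻¹, so a straight logarithmic line through temperature gives spring at least 1.08 h⁻¹ and a crossing by 1.46 h. Teal's late slope, scaled to spring's smaller excess, is 0.0987 h⁻¹, which yields 36.1 %. The weak link is that this growth has not been warmed, so it takes the one temperature factor the runs offer, 4.01, and the committed figure for spring becomes 83.4 %.

The forecast, holding that “Colder flasks stay at zero”, named spring highest at 53 %, below the figure reckoned here, with dawn, dusk and autumn at 0 %.

The flasks give 94.4 % in spring, 2.22 % in dawn, 0 % in dusk and 0 % in autumn.

    free monomer + living end → monomer in chains + living end, rate k1*[living end]*[free monomer] (k = 0.724 L mol⁻¹ min⁻¹, Ea = 45.0 kJ mol⁻¹)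
    initiator + impurity → spent initiator (k = 6.90 L mol⁻¹ min⁻¹, Ea = 50.0 kJ mol⁻¹)
    free monomer + initiator → living end + monomer in chains (k = 0.00156 L mol⁻¹ min⁻¹, Ea = 80.0 kJ mol⁻¹)
    pre-initiator → initiator (k = 0.00100 min⁻¹, Ea = 103 kJ mol⁻¹)
    (constants at 40 °C)

Spring's pre-initiator, 0.328 % of its charge at 3.00 h, means an activation constant of 1.91 h⁻¹, so its debt of 1.57 puts the reckoned moment at which the initiator released in spring totals the impurity charged at 0.822 h, yet spring still holds 4.01 % of its impurity at 6.00 h. The neighbour of spring kept at 45 °C carries the same charges and the same debt, but its 51 % of pre-initiator left at 6.00 h means a constant of 0.112 h⁻¹, which puts its reckoned crossing at 14.0 h, later than its run lasts. That neighbour ends with 45 % of its impurity left and 6.43 % monomer in chains.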